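## Retrosynthetic overview

1. The C6 side chain comes last. The acid derives from its aldehyde, and the aldehyde from an amine-catalysed Michael addition of the free ring-A enol to (E)-hex-2-enal, which sets the side-chain centre. The enol derives from its O7 2-(trimethylsilyl)ethyl ether, and that from its 8,8a-dihydro form.
2. Ring A (C4a, C5, C6, C7, C8, C8a) is cut at C8–C8a. The dihydro compound is the 6π valence isomer of a hexatriene. The hexatriene is the 4π-opened form of a cyclobutenolate (four-membered ring C5, C6, C7, C8), built from 5-magnesiated ring B and a 4,4-dialkyl-3-alkoxycyclobutenone.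
3. Enabling feature: C8a is both the O1 enol-ether carbon of ring B and the β-carbon of the C8a=C4a–C4=O enone, while C8 ends the C5(O)=C6–C7(O)=C8 dienolate. The six ring-A carbons therefore form one acceptor/donor-substituted hexatriene with C8 and C8a as its termini.
4. The cyclobutenone derives from a dialkylketene and an ynol ether by [2+2] cycloaddition. The ketene acid derives from the (R)-limonene skeleton by cleavage of its C1–C2 ring bond, which keeps the isopropenyl-bearing stereocentre. Ring B derives from a syn-aldol adduct.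
5. Order of ring formation: temporary cyclobutene (step 8), ring B (step 12), ring A (step 14).

Key step: step 14

Remark: each enolised β-tricarbonyl unit is drawn as one tautomer, the Michael adduct is drawn as the open aldehyde although it should rest largely as its lactols, and chromene numbering (O1 to C8a) is used for the bicyclic compounds and their precursors.

## Route

Step 1
Reactants: 1 (+)-limonene oxide, (4R)-1-methyl-4-(prop-1-en-2-yl)-7-oxabicyclo[4.1.0]heptane, commercial cis/trans mixture
Product: 2 (3R)-6-oxo-3-(prop-1-en-2-yl)heptanal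
Conditions: H5IO6, THF/H2O, 0 °C to 25 °C
Reagents that add atoms: water, O
Why: Hydrolysis of either epoxide isomer to the 1,2-diol followed by Malaprade glycol cleavage cuts the C1–C2 ring bond of the terpene and leaves the remote stereocentre and the isopropenyl group untouched.

Step 2
Reactants: 2 (3R)-6-oxo-3-(prop-1-en-2-yl)heptanal; 3 methyltriphenylphosphonium bromide
Product: 4 (5R)-2-methyl-5-(prop-1-en-2-yl)octa-1,7-diene
Conditions: 3 (excess), KOtBu, THF, 0 °C to 25 °C
Reagents that add atoms: methyltriphenylphosphonium bromide (3), C[P+](c1ccccc1)(c1ccccc1)c1ccccc1.[Br-]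
Why: A double Wittig methylenation converts the aldehyde and the methyl ketone faster than the ylide enolises them, and the stereocentre is not alpha to either carbonyl.

Step 3
Reactants: 4 (5R)-2-methyl-5-(prop-1-en-2-yl)octa-1,7-diene
Product: 5 (4R)-7-methyl-4-(prop-1-en-2-yl)oct-7-en-1-ol
Conditions: (Me2CHCHMe)2BH (from BH3·THF and 2-methylbut-2-ene), THF, 0 °C; then NaOH, H2O2
Reagents that add atoms: hydrogen peroxide, OO
Why: In this Brown hydroboration–oxidation the bulky dialkylborane should select the single monosubstituted vinyl group over the two 1,1-disubstituted alkenes and place oxygen on the terminal carbon.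

Step 4
Reactants: 5 (4R)-7-methyl-4-(prop-1-en-2-yl)oct-7-en-1-ol
Product: 6 (4R)-7-methyl-4-(prop-1-en-2-yl)oct-7-enoic acid
Conditions: TEMPO (cat.), PhI(OAc)2, MeCN/H2O, 25 °C
Reagents that add atoms: water, O
Why: The oxoammonium (TEMPO) oxidation passes through the aldehyde hydrate to the acid and does not touch isolated alkenes.

Step 5
Reactants: 6 (4R)-7-methyl-4-(prop-1-en-2-yl)oct-7-enoic acid; 7 prenyl bromide
Product: 8 (2RS,4R)-7-methyl-2-(3-methylbut-2-en-1-yl)-4-(prop-1-en-2-yl)oct-7-enoic acid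
Conditions: LiN(iPr)2 (2.2 equiv), THF/DMPU, −78 °C to 0 °C; 7; dilute HCl work-up
Reagents that add atoms: prenyl bromide (7), CC(C)=CCBr
Why: SN2 alkylation of the carboxylic acid dianion with the allylic bromide installs the prenyl arm, and the new C2 centre needs no control because step 8 erases it.

Step 6
Reactants: 9 2-(trimethylsilyl)ethanol; 10 trichloroethylene
Product: 11 (E)-1,2-dichlorovinyl 2-(trimethylsilyl)ethyl ether
Conditions: KH, THF, 0 °C; 10, −50 °C to 25 °C
Reagents that add atoms: trichloroethylene (10), ClC=C(Cl)Cl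
Why: Elimination of trichloroethylene to dichloroacetylene and trans addition of the alkoxide is the standard addition–elimination entry to dichlorovinyl ethers.

Step 7
Reactants: 11 (E)-1,2-dichlorovinyl 2-(trimethylsilyl)ethyl ether
Product: 13 [2-(ethynyloxy)ethyl]trimethylsilane, via lithium alkoxyacetylide 12 (not isolated)
Conditions: n-BuLi (2.2 equiv), Et2O, −78 °C to −40 °C; MeOH
Reagents that add atoms: none
Why: β-Elimination to the chloroalkyne, chlorine–lithium exchange and protonation form the established route from dichlorovinyl ethers to terminal ynol ethers.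

Step 8
Reactants: 8 (2RS,4R)-7-methyl-2-(3-methylbut-2-en-1-yl)-4-(prop-1-en-2-yl)oct-7-enoic acid; 13 [2-(ethynyloxy)ethyl]trimethylsilane
Product: 16 4-(3-methylbut-2-en-1-yl)-4-[(2R)-5-methyl-2-(prop-1-en-2-yl)hex-5-en-1-yl]-3-[2-(trimethylsilyl)ethoxy]cyclobut-2-en-1-one (both C4 epimers), via acid chloride 14 (not isolated), via dialkylketene 15 (not isolated)
Conditions: Me2C=C(Cl)NMe2, CH2Cl2, 0 °C; then 13 (excess), Et3N, toluene, 60 °C
Reagents that add atoms: none
Why: Acid-free chloride formation, Staudinger-type dehydrochlorination and thermal ketene–ynol ether [2+2] cycloaddition give the 3-alkoxycyclobutenone, since polarity joins the ketene carbonyl carbon to the unsubstituted alkyne carbon and the excess electron-rich alkyne should outrun the pendant alkenes.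

Step 9
Reactants: 17 (4S)-4-benzyl-3-propanoyl-1,3-oxazolidin-2-one; 18 acetaldehyde
Product: 20 (4S)-4-benzyl-3-[(2S,3R)-3-hydroxy-2-methylbutanoyl]-1,3-oxazolidin-2-one, via Z-boron enolate 19 (not isolated)
Conditions: Bu2BOSO2CF3, Et3N, CH2Cl2, −78 °C to 0 °C; 18, −78 °C; H2O2, MeOH, pH 7 buffer
Reagents that add atoms: acetaldehyde (18), CC=O
Why: In the Evans syn-aldol reaction the Z-boron enolate reacts through a Zimmerman–Traxler chair on the face left open by the benzyl group, which sets both future ring-B centres as (2S,3R).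

Step 10
Reactants: 20 (4S)-4-benzyl-3-[(2S,3R)-3-hydroxy-2-methylbutanoyl]-1,3-oxazolidin-2-one; 21 N,O-dimethylhydroxylamine hydrochloride
Product: 22 (2S,3R)-3-hydroxy-N-methoxy-N,2-dimethylbutanamide
Conditions: 21, AlMe3, CH2Cl2, −10 °C to 25 °C; dilute HCl work-up
Reagents that add atoms: N,O-dimethylhydroxylamine hydrochloride (21), CNOC.Cl
Why: Aluminium amide transamidation, assisted by the free β-hydroxyl group, removes the auxiliary without enolising the alpha centre.

Step 11
Reactants: 22 (2S,3R)-3-hydroxy-N-methoxy-N,2-dimethylbutanamide; 23 ethynylmagnesium bromide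
Product: 24 (4S,5R)-5-hydroxy-4-methylhex-1-yn-3-one
Conditions: 23 (excess), THF, −20 °C to 0 °C; aq NH4Cl
Reagents that add atoms: ethynylmagnesium bromide (23), C#C[Mg]Br
Why: In the Weinreb ketone synthesis the chelated tetrahedral adduct survives until work-up, so that neither over-addition nor retro-aldol cleavage of the magnesium alkoxide should intervene.

Step 12
Reactants: 24 (4S,5R)-5-hydroxy-4-methylhex-1-yn-3-one
Product: 25 (2R,3S)-2,3-dimethyl-2,3-dihydro-4H-pyran-4-one
Conditions: AgOSO2CF3 (cat.), CH2Cl2, 25 °C, dark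
Reagents that add atoms: none
Why: The π-acid-catalysed 6-endo-dig oxa-Michael cycloisomerisation closes ring B with both C–O and C–C stereocentres intact, and the neutral medium protects the cis relationship at C3.

Step 13
Reactants: 25 (2R,3S)-2,3-dimethyl-2,3-dihydro-4H-pyran-4-one
Product: 26 (2R,3S)-5-iodo-2,3-dimethyl-2,3-dihydro-4H-pyran-4-one
Conditions: N-iodosuccinimide, MeCN, 0 °C to 25 °C
Reagents that add atoms: N-iodosuccinimide, O=C1CCC(=O)N1I
Why: Electrophilic alpha-iodination of the vinylogous ester occurs at its only nucleophilic carbon, C5, without base.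

Step 14
Reactants: 26 (2R,3S)-5-iodo-2,3-dimethyl-2,3-dihydro-4H-pyran-4-one; 16 4-(3-methylbut-2-en-1-yl)-4-[(2R)-5-methyl-2-(prop-1-en-2-yl)hex-5-en-1-yl]-3-[2-(trimethylsilyl)ethoxy]cyclobut-2-en-1-one
Product: 30 (2R,3S,8R,8aR)-5-hydroxy-2,3-dimethyl-8-(3-methylbut-2-en-1-yl)-8-[(2R)-5-methyl-2-(prop-1-en-2-yl)hex-5-en-1-yl]-7-[2-(trimethylsilyl)ethoxy]-2,3,8,8a-tetrahydro-4H-chromen-4-one, via magnesiated pyranone 27 (not isolated), via cyclobutenolate 28 (not isolated), via oxido-hexatriene 29 (not isolated)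
Conditions: 26, iPrMgCl·LiCl, THF, −40 °C; LaCl3·2LiCl, then 16, −78 °C to 25 °C; aq NH4Cl
Reagents that add atoms: none
Why: Iodine–magnesium exchange turns 26 into 27, which adds 1,2 to the strained carbonyl of 16; the cyclobutenolate 28 opens by oxido-accelerated conrotatory 4π electrocyclic cleavage of its C5–C8 bond, driven by release of the four-ring strain, and the 3-oxido-hexatriene 29 closes by thermal disrotatory 6π electrocyclisation between C8 and C8a to the chelated magnesium β-diketonate of 30. The closest known reaction type is the two-carbon ring expansion of cyclobutenones by alkenylmetal addition, 4π opening and 6π closure, a relative of the Moore and Danheiser ring expansions, and 29 carries the acceptor-on-C2 (C4=O), donor-on-C3 and donor-on-C5 pattern that is known to let such closures run at or below room temperature. Ring A is the only ring closed, in a 6π disrotatory mode that equals a 6-endo-trig vinylogous Michael closure, with Mg2+ bridging O5 and O4 to hold the s-cis,s-cis conformer. Torquoselectivity (oxido group outward) places ring B inward on C5, as the Z-triene requires, and through conrotation turns inward the C8 arm that is cis to the oxido group; because 27 should approach the carbonyl past the flat prenyl arm and away from the β-branched arm, both C4 epimers of 16 should converge on the triene with the branched arm inside and prenyl outside. C8 is then fixed by disrotation relative to the transient centre C8a: bond formation on the face of ring B opposite to its two cis methyl groups lifts H-8a and the inside arm onto the methyl-bearing face, which corresponds to (8R,8aR). The step needs 1,2- over 1,4-addition, C- over O-cyclisation and survival of the epimerisable C3–H, and these are secured by the hard magnesium/lanthanum reagent, by the alkyl block on O7 and by the fact that the hindered dienolate arises from C–C cleavage and not from an external base.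

Step 15
Reactants: 30 (2R,3S,8R,8aR)-5-hydroxy-2,3-dimethyl-8-(3-methylbut-2-en-1-yl)-8-[(2R)-5-methyl-2-(prop-1-en-2-yl)hex-5-en-1-yl]-7-[2-(trimethylsilyl)ethoxy]-2,3,8,8a-tetrahydro-4H-chromen-4-one
Product: 31 (2R,3S,8S)-2,3-dimethyl-8-(3-methylbut-2-en-1-yl)-8-[(2R)-5-methyl-2-(prop-1-en-2-yl)hex-5-en-1-yl]-7-[2-(trimethylsilyl)ethoxy]-2,3-dihydro-4H-chromene-4,5(8H)-dione (same spatial arrangement at C8; the descriptor changes with the priorities)
Conditions: DDQ, 1,4-dioxane, 25 °C
Reagents that add atoms: none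
Why: Quinone dehydrogenation abstracts the hydride at C8a, which is activated by O1 and by the adjacent enol, restores the C4a=C8a double bond and erases the transient centre while C8 cannot change.

Step 16
Reactants: 31 (2R,3S,8S)-2,3-dimethyl-8-(3-methylbut-2-en-1-yl)-8-[(2R)-5-methyl-2-(prop-1-en-2-yl)hex-5-en-1-yl]-7-[2-(trimethylsilyl)ethoxy]-2,3-dihydro-4H-chromene-4,5(8H)-dione
Product: 32 (2R,3S,8R)-5-hydroxy-2,3-dimethyl-8-(3-methylbut-2-en-1-yl)-8-[(2R)-5-methyl-2-(prop-1-en-2-yl)hex-5-en-1-yl]-2,3-dihydro-4H-chromene-4,7(8H)-dione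
Conditions: Bu4NF, AcOH, THF, 0 °C to 25 °C
Reagents that add atoms: none
Why: Fluoride-induced Peterson-type fragmentation of the 2-silylethyl group expels the vinylogous carboxylate under buffered conditions, which spare C3–H, ring B and the acid-sensitive alkenes.

Step 17
Reactants: 32 (2R,3S,8R)-5-hydroxy-2,3-dimethyl-8-(3-methylbut-2-en-1-yl)-8-[(2R)-5-methyl-2-(prop-1-en-2-yl)hex-5-en-1-yl]-2,3-dihydro-4H-chromene-4,7(8H)-dione; 33 (E)-hex-2-enal
Product: 34 (3S)-3-[(2R,3S,8R)-5-hydroxy-2,3-dimethyl-8-(3-methylbut-2-en-1-yl)-8-[(2R)-5-methyl-2-(prop-1-en-2-yl)hex-5-en-1-yl]-4,7-dioxo-3,4,7,8-tetrahydro-2H-chromen-6-yl]hexanal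
Conditions: 33, (R)-2-[diphenyl(trimethylsilyloxy)methyl]pyrrolidine (cat.), PhCO2H (cat.), CH2Cl2, 25 °C
Reagents that add atoms: (E)-hex-2-enal (33), CCC/C=C/C=O
Why: In this iminium-catalysed Michael addition of a cyclic 1,3-dicarbonyl nucleophile, C6 is the only free nucleophilic carbon and the bulky group of the (R)-catalyst shields one face of the E-iminium ion, so that the side-chain centre should form as (S) under catalyst control.

Step 18
Reactants: 34 (3S)-3-[(2R,3S,8R)-5-hydroxy-2,3-dimethyl-8-(3-methylbut-2-en-1-yl)-8-[(2R)-5-methyl-2-(prop-1-en-2-yl)hex-5-en-1-yl]-4,7-dioxo-3,4,7,8-tetrahydro-2H-chromen-6-yl]hexanal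
Product: 35 (3S)-3-[(2R,3S,8R)-5-hydroxy-2,3-dimethyl-8-(3-methylbut-2-en-1-yl)-8-[(2R)-5-methyl-2-(prop-1-en-2-yl)hex-5-en-1-yl]-4,7-dioxo-3,4,7,8-tetrahydro-2H-chromen-6-yl]hexanoic acid
Conditions: NaClO2, NaH2PO4, 2-methylbut-2-ene (large excess), t-BuOH/H2O, 0 °C
Reagents that add atoms: sodium chlorite, [Na+].[O-]Cl=O
Why: The Pinnick oxidation works on the aldehyde in equilibrium with its lactols at a mildly acidic pH that allows no retro-Michael loss of the new centre, and the alkene scavenger takes up the hypochlorous acid before it can reach the enol or the side-chain alkenes.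

## Compound list

1 | (+)-limonene oxide, (4R)-1-methyl-4-(prop-1-en-2-yl)-7-oxabicyclo[4.1.0]heptane (cis/trans mixture) | CC12OC1C[C@@H](CC2)C(C)=C | starting material
2 | (3R)-6-oxo-3-(prop-1-en-2-yl)heptanal | O=CC[C@@H](CCC(C)=O)C(C)=C | intermediate
3 | methyltriphenylphosphonium bromide | C[P+](c1ccccc1)(c1ccccc1)c1ccccc1.[Br-] | starting material
4 | (5R)-2-methyl-5-(prop-1-en-2-yl)octa-1,7-diene | C=CC[C@@H](CCC(C)=C)C(C)=C | intermediate
5 | (4R)-7-methyl-4-(prop-1-en-2-yl)oct-7-en-1-ol | OCCC[C@@H](CCC(C)=C)C(C)=C | intermediate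
6 | (4R)-7-methyl-4-(prop-1-en-2-yl)oct-7-enoic acid | OC(=O)CC[C@@H](CCC(C)=C)C(C)=C | intermediate
7 | prenyl bromide | CC(C)=CCBr | starting material
8 | (2RS,4R)-7-methyl-2-(3-methylbut-2-en-1-yl)-4-(prop-1-en-2-yl)oct-7-enoic acid | OC(=O)C(CC=C(C)C)C[C@@H](CCC(C)=C)C(C)=C | intermediate
9 | 2-(trimethylsilyl)ethanol | OCC[Si](C)(C)C | starting material
10 | trichloroethylene | ClC=C(Cl)Cl | starting material
11 | (E)-1,2-dichlorovinyl 2-(trimethylsilyl)ethyl ether | Cl/C=C(/Cl)OCC[Si](C)(C)C | intermediate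
12 | lithium 2-[2-(trimethylsilyl)ethoxy]ethynide | [Li]C#COCC[Si](C)(C)C | intermediate
13 | [2-(ethynyloxy)ethyl]trimethylsilane | C#COCC[Si](C)(C)C | intermediate
14 | acid chloride of 8 | ClC(=O)C(CC=C(C)C)C[C@@H](CCC(C)=C)C(C)=C | intermediate
15 | dialkylketene from 14 | O=C=C(CC=C(C)C)C[C@@H](CCC(C)=C)C(C)=C | intermediate
16 | 4-(3-methylbut-2-en-1-yl)-4-[(2R)-5-methyl-2-(prop-1-en-2-yl)hex-5-en-1-yl]-3-[2-(trimethylsilyl)ethoxy]cyclobut-2-en-1-one (both C4 epimers) | O=C1C=C(OCC[Si](C)(C)C)C1(CC=C(C)C)C[C@@H](CCC(C)=C)C(C)=C | intermediate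
17 | (4S)-4-benzyl-3-propanoyl-1,3-oxazolidin-2-one | CCC(=O)N1[C@@H](Cc2ccccc2)COC1=O | starting material
18 | acetaldehyde | CC=O | starting material
19 | Z-dibutylboron enolate of 17 | C/C=C(\OB(CCCC)CCCC)N1[C@@H](Cc2ccccc2)COC1=O | intermediate
20 | (4S)-4-benzyl-3-[(2S,3R)-3-hydroxy-2-methylbutanoyl]-1,3-oxazolidin-2-one | C[C@@H](O)[C@H](C)C(=O)N1[C@@H](Cc2ccccc2)COC1=O | intermediate
21 | N,O-dimethylhydroxylamine hydrochloride | CNOC.Cl | starting material
22 | (2S,3R)-3-hydroxy-N-methoxy-N,2-dimethylbutanamide | C[C@@H](O)[C@H](C)C(=O)N(C)OC | intermediate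
23 | ethynylmagnesium bromide | C#C[Mg]Br | starting material
24 | (4S,5R)-5-hydroxy-4-methylhex-1-yn-3-one | C[C@@H](O)[C@H](C)C(=O)C#C | intermediate
25 | (2R,3S)-2,3-dimethyl-2,3-dihydro-4H-pyran-4-one | C1=CO[C@H](C)[C@H](C)C1=O | intermediate
26 | (2R,3S)-5-iodo-2,3-dimethyl-2,3-dihydro-4H-pyran-4-one | IC1=CO[C@H](C)[C@H](C)C1=O | intermediate
27 | 5-(chloromagnesio) derivative of 25 | Cl[Mg]C1=CO[C@H](C)[C@H](C)C1=O | intermediate
28 | chloromagnesium cyclobutenolate, oxido group cis to the β-branched arm (pair of diastereomers from the two epimers of 16) | Cl[Mg]OC1(C2=CO[C@H](C)[C@H](C)C2=O)C=C(OCC[Si](C)(C)C)C1(CC=C(C)C)C[C@@H](CCC(C)=C)C(C)=C | intermediate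
29 | chloromagnesium 3-oxido-hexatriene, ring B and the β-branched arm inside | Cl[Mg]O/C(C1=CO[C@H](C)[C@H](C)C1=O)=C/C(OCC[Si](C)(C)C)=C(/CC=C(C)C)C[C@@H](CCC(C)=C)C(C)=C | intermediate
30 | (2R,3S,8R,8aR)-5-hydroxy-2,3-dimethyl-8-(3-methylbut-2-en-1-yl)-8-[(2R)-5-methyl-2-(prop-1-en-2-yl)hex-5-en-1-yl]-7-[2-(trimethylsilyl)ethoxy]-2,3,8,8a-tetrahydro-4H-chromen-4-one | C=C(C)CC[C@H](C[C@@]1(CC=C(C)C)C(OCC[Si](C)(C)C)=CC(O)=C2[C@@H]1O[C@H](C)[C@H](C)C2=O)C(=C)C | intermediate
31 | (2R,3S,8S)-2,3-dimethyl-8-(3-methylbut-2-en-1-yl)-8-[(2R)-5-methyl-2-(prop-1-en-2-yl)hex-5-en-1-yl]-7-[2-(trimethylsilyl)ethoxy]-2,3-dihydro-4H-chromene-4,5(8H)-dione | C=C(C)CC[C@H](C[C@@]1(CC=C(C)C)C(OCC[Si](C)(C)C)=CC(=O)C2=C1O[C@H](C)[C@H](C)C2=O)C(=C)C | intermediate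
32 | (2R,3S,8R)-5-hydroxy-2,3-dimethyl-8-(3-methylbut-2-en-1-yl)-8-[(2R)-5-methyl-2-(prop-1-en-2-yl)hex-5-en-1-yl]-2,3-dihydro-4H-chromene-4,7(8H)-dione | C=C(C)CC[C@H](C[C@@]1(CC=C(C)C)C(=O)C=C(O)C2=C1O[C@H](C)[C@H](C)C2=O)C(=C)C | intermediate
33 | (E)-hex-2-enal | CCC/C=C/C=O | starting material
34 | (3S)-3-[(2R,3S,8R)-5-hydroxy-2,3-dimethyl-8-(3-methylbut-2-en-1-yl)-8-[(2R)-5-methyl-2-(prop-1-en-2-yl)hex-5-en-1-yl]-4,7-dioxo-3,4,7,8-tetrahydro-2H-chromen-6-yl]hexanal | C=C(C)CC[C@H](C[C@@]1(CC=C(C)C)C(=O)C([C@@H](CCC)CC=O)=C(O)C2=C1O[C@H](C)[C@H](C)C2=O)C(=C)C | intermediate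
35 | (3S)-3-[(2R,3S,8R)-5-hydroxy-2,3-dimethyl-8-(3-methylbut-2-en-1-yl)-8-[(2R)-5-methyl-2-(prop-1-en-2-yl)hex-5-en-1-yl]-4,7-dioxo-3,4,7,8-tetrahydro-2H-chromen-6-yl]hexanoic acid | C=C(C)CC[C@H](C[C@@]1(CC=C(C)C)C(=O)C([C@@H](CCC)CC(=O)O)=C(O)C2=C1O[C@H](C)[C@H](C)C2=O)C(=C)C | target

## Step count and risks

Total step count: 18. Longest linear sequence: 11 steps (1, 2, 3, 4, 5, 8, 14, 15, 16, 17, 18).

**Step 14.**
- What may go wrong: the magnesiated pyranone may ring-open by β-elimination before it adds. The 1,2-addition to the hindered carbonyl may be sluggish. Weak discrimination between the two C8 arms, or between the two faces of ring B, would erode the C8 configuration.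
- Fallback: it sets out from 16 and 26, comes back at 30, and replaces the strain-driven cascade by stepwise acylation and an anionic closure.
- Heating 16 with free N,O-dimethylhydroxylamine in toluene should open it to the vinylketene. The amine traps this as (6R)-N-methoxy-N,9-dimethyl-4-(3-methylbut-2-en-1-yl)-6-(prop-1-en-2-yl)-3-[2-(trimethylsilyl)ethoxy]deca-2,9-dienamide F1.
- Addition of 27, made from 26 as before, in a Weinreb ketone synthesis gives the 5-acyl dihydropyranone F2.
- Brief treatment with LiN(SiMe3)2 in THF at −78 °C removes the proton at the future C8. The lithium dienolate then closes by intramolecular vinylogous Michael addition to 30, and C8 epimers would be separated at this stage.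

**Step 15.**
- What may go wrong: the prenyl group may suffer competing allylic oxidation. Ring B may open by retro-oxa-Michael reaction before the hydride is removed.
- Fallback: it sets out from 22 (with 16), comes back at 31, and moves the oxidation level into ring B, so that no oxidant is needed.
- Lithium (phenylthio)acetylide adds to 22 to give (4S,5R)-5-hydroxy-4-methyl-1-(phenylthio)hex-1-yn-3-one F3.
- Cycloisomerisation with AgOSO2CF3 gives (2R,3S)-2,3-dimethyl-6-(phenylthio)-2,3-dihydro-4H-pyran-4-one F4.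
- N-iodosuccinimide gives its 5-iodo derivative F5.
- Exchange with iPrMgCl·LiCl, addition to 16 and the same 4π/6π sequence lead to the 8a-phenylthio adduct F6, which loses thiophenolate by β-elimination and delivers 31 directly. The larger inside group at C8a may slow the closure.

**Step 17.**
- What may go wrong: C–C bond formation at the doubly flanked C6 may be slow. The reversible addition may lose enantiofacial control.
- Fallback: it sets out from 32, comes back at 35, and changes from iminium activation to an acyl azolium annulation at the acid oxidation level.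
- Commercial hex-2-ynal is used with the enantiomer of the aminoindanol-derived N-mesityl triazolium chloride that delivers the (S)-centre, and with iPr2NEt as base. This should convert 32 in a redox-neutral Claisen-type annulation into the enol δ-lactone F7, closed on O7.
- Mild hydrolysis with LiOH in THF/H2O at 0 °C opens F7 to 35 and makes steps 17 and 18 unnecessary.

## Further compounds

F1 | step 14 | (6R)-N-methoxy-N,9-dimethyl-4-(3-methylbut-2-en-1-yl)-6-(prop-1-en-2-yl)-3-[2-(trimethylsilyl)ethoxy]deca-2,9-dienamide (C4 epimers and alkene isomers inconsequential) | CON(C)C(=O)C=C(OCC[Si](C)(C)C)C(CC=C(C)C)C[C@@H](CCC(C)=C)C(C)=C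
F2 | step 14 | (2R,3S)-2,3-dimethyl-5-{(6R)-9-methyl-4-(3-methylbut-2-en-1-yl)-6-(prop-1-en-2-yl)-3-[2-(trimethylsilyl)ethoxy]deca-2,9-dienoyl}-2,3-dihydro-4H-pyran-4-one | O=C(C=C(OCC[Si](C)(C)C)C(CC=C(C)C)C[C@@H](CCC(C)=C)C(C)=C)C1=CO[C@H](C)[C@H](C)C1=O
F3 | step 15 | (4S,5R)-5-hydroxy-4-methyl-1-(phenylthio)hex-1-yn-3-one | C[C@@H](O)[C@H](C)C(=O)C#CSc1ccccc1
F4 | step 15 | (2R,3S)-2,3-dimethyl-6-(phenylthio)-2,3-dihydro-4H-pyran-4-one | C1=C(Sc2ccccc2)O[C@H](C)[C@H](C)C1=O
F5 | step 15 | (2R,3S)-5-iodo-2,3-dimethyl-6-(phenylthio)-2,3-dihydro-4H-pyran-4-one | IC1=C(Sc2ccccc2)O[C@H](C)[C@H](C)C1=O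
F6 | step 15 | 8a-phenylthio analogue of 30 (sulfur cis to the β-branched arm) | C=C(C)CC[C@H](C[C@@]1(CC=C(C)C)C(OCC[Si](C)(C)C)=CC(O)=C2[C@]1(Sc3ccccc3)O[C@H](C)[C@H](C)C2=O)C(=C)C
F7 | step 17 | enol δ-lactone of 35 closed on O7, (S) at the propyl-bearing carbon | C=C(C)CC[C@H](C[C@@]1(CC=C(C)C)C3=C([C@@H](CCC)CC(=O)O3)C(=O)C2=C1O[C@H](C)[C@H](C)C2=O)C(=C)C
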